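Count turnovers before anything else.

| flask | starting material | second substrate | free catalyst | added ligand | remark | time |
|---|---|---|---|---|---|---|
| summer | 0.050 M | 1.5 equiv | 0.2 mol% | 0.14 mM | run made earlier |  |
| winter | 0.10 M | 1 equiv | 0.2 mol% | 0.14 mM | run made earlier |  |
| Thursday's | 0.050 M | 1.00 equiv | 0.2 mol% | 0.14 mM |  | 12 min |
| Sunday's | 0.050 M | 1.00 equiv | 0.2 mol% | 0.28 mM |  | 12 min |

| run | time / min | target / % | starting material / % |
|---|---|---|---|
| summer | 1.33 | 9 | 91 |
| summer | 2.50 | 17 | 84 |
| summer | 4.00 | 27 | 74 |
| summer | 5.00 | 36 | 67 |
| summer | 6.00 | 43 | 55 |
| summer | 8.00 | 55 | 46 |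
| winter | 0.500 | 6 | 96 |
| winter | 1.33 | 9 | 91 |
| winter | 2.50 | 18 | 82 |
| winter | 4.00 | 28 | 72 |
| winter | 6.00 | 45 | 60 |
| winter | 8.00 | 54 | 44 |

(readings scatter by 2 percentage points)

- which of the two there is more of at the end, Thursday's (isomer of the product / target)
- which of the two there is more of at the end, Sunday's (isomer of the product / target)
- final target, as a percentage of the starting material charged, in Thursday's
- final target, as a percentage of the starting material charged, in Sunday's

- the numbers in the tables scatter with a standard deviation of 2 percentage points
- no earlier run changes the charge of added ligand; that part of a forecast is a guess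

What do the two runs share? The curve of target percent against time, within the scatter of the readings. At 8.00 min, the summer run shows 55% target and the winter run 54%. Yet the winter run holds twice the starting material, at the same loading.

What do you carry from that? One number, 34.1 min⁻¹, from those two last readings. It is the turnover frequency, target made per minute per catalyst charged.

And Thursday's? The loading is the same, so my first answer is 81.8% of the charge turned over in 12 min.

Now go round again. Does that clock hold so far down? Put the answer back. By that estimate c(starting material) reaches 0.00912 M, less than the 0.0230 M of the summer run's last reading. So the last minutes of Thursday's are untested. I expect target below my first answer.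

Sunday's doubles the ligand. What then? I guess. Ligand per catalyst was 0.700 in the winter run and 1.40 in the summer run, and the last readings agree. Sunday's has 2.80, so I keep the same clock for it, without proof.

The forecast named target for Thursday's and target for Sunday's. It gave 80% (71% to 88%) for Thursday's and 75% (45% to 90%) for Sunday's, adding: “Sunday's ratio of 2.8 lies outside the tested range, so this is a guess”.

Thursday's ends with 74.2% target and 5.43% isomer of the product. Sunday's ends with 72.2% target and 4.85% isomer of the product.

    starting material + free catalyst ⇌ catalyst intermediate A (K = 3900 M⁻¹, k = 380 M⁻¹ s⁻¹)
    catalyst intermediate A → free catalyst + target (k = 0.640 s⁻¹)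
    second substrate + free catalyst ⇌ catalyst intermediate B (K = 24.0 M⁻¹, k = 15.0 M⁻¹ s⁻¹)
    catalyst intermediate B → free catalyst + second product (k = 1.00 s⁻¹)
    target + free catalyst ⇌ isomer of the product + free catalyst, rate k5*[free catalyst]*[target] forward; the back reaction follows from the equilibrium constant (K = 0.450, k = 26.0 M⁻¹ s⁻¹)
    free catalyst + added ligand ⇌ idle complex (K = 18000 M⁻¹, k = 18.0 M⁻¹ s⁻¹)

In Thursday's the isomer of the product stood at 0.949% of the starting material charged at 6.00 min. Counting target and isomer together, Thursday's ran on average at 33.2 min⁻¹ over its 12 min, against the carried 34.1 min⁻¹. Now take the neighbouring flask, Sunday's with 0.12 mol% of free catalyst. The carried turnover frequency gives it 49.1% turned over in 12 min. That neighbouring flask ends with 46.9% target and 1.31% isomer of the product. Its starting material, at 51.7%, is more than its target.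

(The readings were computed on assumed constants.)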